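**Target:** (2S,3S)-2-[(14S)-14-hydroxypentadecyl]-4-methylidene-5-oxooxolane-3-carboxylic acid (18)

## Analysis of the target

The target 18 has one ring, an oxolan-2-one (ring A: O1, C2, C3, C4, C5, with C5 the lactone carbonyl). It carries an unbranched C15 chain (C1'–C15') at C2, a free carboxylic acid at C3 and an exocyclic methylidene at C4. The ring stereocentres C2 and C3 are contiguous and cis (both S), the thermodynamically less favoured arrangement of a 2,3-disubstituted paraconic acid. The third stereocentre, the (S)-carbinol C14', is separated from C2 by thirteen methylene groups and cannot direct the ring configuration. The ring must therefore be built under absolute control, because ring epimers that differ only relative to C14' could not be separated in practice. C3–H is α to the carboxyl and allylic to C4=CH2, so base would epimerise it to trans or move the double bond into the ring; the methylene lactone is also a Michael acceptor and the lactone opens in base. The difficulty is to form the C2–C3 bond with kinetic cis control and catalyst-derived absolute control, with methylidene and carboxyl already in place so that no basic step follows. The feature that invites the chosen move is the array O1–C2H–C3H(CO2H)–C4(=CH2)–C5(=O) of ring A: the C2–O1 carbinol is homoallylic to C4=CH2 and C4 bears the acyl carbon C5. This is the retron of a carbonyl 2-(alkoxycarbonyl)allylation with lactonisation, and the cis C2/C3 relationship is the retron of a closed chair transition state.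

## Retrosynthetic reasoning

**18 ⇒ 17.** Only O–C(tert-butyl) and O–Si bonds are cut. The C3 acid is carried as a tert-butyl ester and the C14' alcohol as a silyl ether, so both fall in one acid step and no base is needed after ring A exists.

**17 ⇒ 15 + 7 (key disconnection).** The C2–C3 bond and the O1–C5 acyl–oxygen bond are cut. C2–C3 is the only bond that joins the two ring stereocentres. Cutting it separates a linear aldehyde 15, which carries only the remote stereocentre, from an achiral C5 allylboronate 7 that already holds C3, C4, the methylidene carbon, C5 and the carboxyl at their final oxidation levels. The forward reaction must add the γ-carbon of 7 to one face of 15 under catalyst control, pass the alkene geometry of 7 on to the cis relationship through a chair transition state, and close ring A by attack of the new C2 oxygen on the methyl ester.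

**7 ⇒ 6.** The C–B bond at the future methylidene carbon is cut back to a C–Br bond. A palladium-catalysed borylation must deliver boron to the CH2 terminus and keep the alkene geometry.

**6 ⇒ 4.** The allylic bromide with the two esters trans is traced to the 1,1-disubstituted alkene 4 by halogen addition and dehydrohalogenation. This fixes the geometry that the key step later reads: CH2Br (later CH2B) cis to the tert-butoxycarbonyl group.

**4 ⇒ 1 + 2.** The C2–C3 bond of the butanedioate and its C=CH2 bond are cut. Alkylation of phosphonate 1 with bromo ester 2 and olefination with a one-carbon aldehyde differentiate the two esters from the start: methyl on the conjugated carboxyl (future C5), tert-butyl on the other (future C3 carboxyl).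

**15 ⇒ 13.** The aldehyde is traced to a terminal alkyne of the same carbon count (anti-Markovnikov hydration through hydroboration), so no protecting group is needed at that chain end.

**13 ⇒ 12 ⇒ 11.** Silyl protection, then the terminal alkyne is traced to an internal alkyne by contra-thermodynamic isomerisation along the chain (alkyne zipper). The full C16 chain can therefore come from one cheap alkyne.

**11 ⇒ 8 + 9.** The side-chain bond C12'–C13' is cut between an acetylide carbon of 8 and the CH2 of epoxide 9. The (S)-carbinol is bought from the chiral pool, and its configuration is not touched again.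

## Alternatives that were turned down

**Alternative 1:** (the textbook route) Disconnection of C2–C3 by an aldol between a succinate enolate and aldehyde 15, lactonisation to the paraconic acid A1, then attachment of the methylidene carbon at C4 by carboxylation–Mannich methylenation or enolate aminomethylation. The forward key step is an auxiliary-controlled boron aldol of a succinyl imide. It was turned down for three reasons.
- The reliable syn-selective aldol maps onto the trans lactone. The imide carbonyl, which lies in the aldol backbone, becomes the C3 carboxyl, and the enolate side arm becomes C4/C5, so syn in the aldol sense is anti in the ring sense. The cis acid A1 needs an anti-selective aldol, for which auxiliaries are less general.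
- The methylidene comes last, through an enolate or magnesium chelate at C4 next to the cis C3–H under basic conditions. This is where epimerisation to trans and double-bond migration are expected.
- Auxiliary attachment and removal plus a two-operation methylenation add four to five steps.

**Alternative 2:** Disconnection of C3–C4 and of the bond from the carbonyl carbon to C2 by a (2+2) cycloaddition of dichloroketene to the (Z)-alkene A2, then Baeyer–Villiger ring expansion of cyclobutanone A3 (O1 inserted next to C2). The cycloaddition is suprafacial on the alkene, so the (Z) geometry would become the cis C2/C3 relationship. It was turned down because: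
- the two ends of A2 are electronically similar, so the regiochemistry of the cycloaddition is not controlled;
- nothing controls absolute configuration unless an auxiliary-bearing enol ether is used, which changes the substitution pattern and lengthens the route;
- after ring expansion, dechlorination, debenzylation, oxidation of the CH2O arm to the acid and the same late methylenation as in Alternative 1 are still needed — well over ten steps for a ring the chosen key step makes in one.

**Alternative 3:** Disconnection of O1–C5 and C4–C5 by palladium-catalysed cyclocarbonylation of the homopropargylic alcohol A4. Carbon monoxide is inserted between the internal alkyne carbon (C4) and the C2 hydroxyl, and the terminal alkyne carbon becomes the methylidene. The forward key step is hydroxyl-directed carbonylative lactonisation of the alkyne. It was turned down because this step creates no stereocentre. A4 must already hold C2 and C3 in the correct relationship, and the direct way to it is an anti-selective aldol of a but-3-ynoate enolate. That enolate is prone to alkyne-to-allene isomerisation, and its α-C–H is doubly activated. The hard part of the problem would only be moved one step back, at the cost of a pressure step with a toxic gas.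

Key step: step 8

Remark: (R)-TRIP is assumed to expose the Re face of aldehyde 15 to boronate 7, as it does for simple allyl and crotyl pinacolboronates; should the sense be opposite, the (S)-acid would be used.

## Route

Step 1
Reactants: 1 trimethyl phosphonoacetate; 2 tert-butyl bromoacetate
Product: 4 4-tert-butyl 1-methyl 2-methylidenebutanedioate, via phosphonosuccinate 3 (not isolated)
Conditions: NaH, THF, 0 °C → rt; then 37% aq. HCHO, K2CO3, rt
Reagents that add atoms: formaldehyde, C=O
Why: Alkylation of the phosphonoacetate carbanion by the α-bromo ester, then Horner–Wadsworth–Emmons olefination of the phosphonosuccinate with formaldehyde; the phosphorus-bearing carbon becomes the alkene carbon, so the methyl ester is conjugated (future C5) and the tert-butyl ester sits on the CH2 arm (future C3 carboxyl).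

Step 2
Reactants: 4 4-tert-butyl 1-methyl 2-methylidenebutanedioate
Product: 6 4-tert-butyl 1-methyl (2Z)-2-(bromomethyl)but-2-enedioate, via dibromide 5 (not isolated)
Conditions: Br2, CH2Cl2, 0 °C → rt; then Et3N (1.05 equiv), Et2O, 0 °C
Reagents that add atoms: bromine, BrBr
Why: Bromine addition gives the vicinal dibromide; triethylamine then removes the acidic C3–H with loss of the tertiary bromide (dehydrobromination). The trisubstituted alkene should form with the two esters trans (fumarate geometry), which places CH2Br cis to the tert-butoxycarbonyl group.

Step 3
Reactants: 6 4-tert-butyl 1-methyl (2Z)-2-(bromomethyl)but-2-enedioate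
Product: 7 4-tert-butyl 1-methyl (2E)-2-[(4,4,5,5-tetramethyl-1,3,2-dioxaborolan-2-yl)methyl]but-2-enedioate
Conditions: B2pin2 (1.1 equiv), Pd2(dba)3 (2.5 mol%), THF, 50 °C
Reagents that add atoms: bis(pinacolato)diboron, CC1(C)OB(OC1(C)C)B1OC(C)(C)C(C)(C)O1
Why: Miyaura-type borylation of an allylic halide: oxidative addition to zerovalent palladium gives a π-allyl complex, and transmetalation with the diboron and C–B reductive elimination at the unsubstituted CH2 terminus give the primary allylboronate. The alkene stays conjugated with both esters in the fumarate geometry (descriptor E only because boron ranks below oxygen).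

Step 4
Reactants: 8 tridec-1-yne; 9 (S)-2-methyloxirane
Product: 11 (2S)-hexadec-4-yn-2-ol, via lithium tridec-1-yn-1-ide 10 (not isolated)
Conditions: n-BuLi, THF, −78 °C; BF3·OEt2 (promoter); then 9, −78 °C; aq. NH4Cl
Reagents that add atoms: none
Why: BF3-promoted SN2 opening of the epoxide by the lithium acetylide at the unsubstituted carbon; no bond to the stereocentre is broken, so the (S) configuration of 9 becomes that of the carbinol.

Step 5
Reactants: 11 (2S)-hexadec-4-yn-2-ol
Product: 12 (2S)-hexadec-15-yn-2-ol
Conditions: KH, H2N(CH2)3NH2, 0 °C → rt; then H2O
Reagents that add atoms: none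
Why: Alkyne zipper reaction: potassium 3-aminopropylamide moves the triple bond along the unbranched chain by propargyl–allenyl proton shifts until the terminal acetylide, the thermodynamic sink, is reached. The secondary alkoxide blocks migration toward C2, whose C–H is not acidic, so the stereocentre is retained.

Step 6
Reactants: 12 (2S)-hexadec-15-yn-2-ol
Product: 13 tert-butyl{[(2S)-hexadec-15-yn-2-yl]oxy}dimethylsilane
Conditions: TBSCl, imidazole, DMF, rt
Reagents that add atoms: tert-butyl(chloro)dimethylsilane, CC(C)(C)[Si](C)(C)Cl
Why: Standard silylation of a secondary alcohol; the silyl ether masks the only protic group before the borane and Brønsted acid steps and is removed by the final acid step.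

Step 7
Reactants: 13 tert-butyl{[(2S)-hexadec-15-yn-2-yl]oxy}dimethylsilane
Product: 15 (15S)-15-{[tert-butyl(dimethyl)silyl]oxy}hexadecanal, via alkenylborane 14 (not isolated)
Conditions: Cy2BH (from BH3·SMe2 and cyclohexene), THF, 0 °C → rt; then 30% H2O2, pH 8 phosphate buffer, 0 °C → rt
Reagents that add atoms: hydrogen peroxide, OO
Why: Anti-Markovnikov syn-hydroboration of the terminal alkyne with a hindered dialkylborane stops at the (E)-1-alkenylborane; buffered peroxide oxidation gives the enol and hence the aldehyde without base-induced aldol chemistry.

Step 8
Reactants: 15 (15S)-15-{[tert-butyl(dimethyl)silyl]oxy}hexadecanal; 7 4-tert-butyl 1-methyl (2E)-2-[(4,4,5,5-tetramethyl-1,3,2-dioxaborolan-2-yl)methyl]but-2-enedioate (1.3 equiv)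
Product: 17 tert-butyl (2S,3S)-2-[(14S)-14-{[tert-butyl(dimethyl)silyl]oxy}pentadecyl]-4-methylidene-5-oxooxolane-3-carboxylate, via borate ester 16 (not isolated)
Conditions: (R)-TRIP [(R)-3,3'-bis(2,4,6-triisopropylphenyl)-1,1'-binaphthalene-2,2'-diyl hydrogen phosphate] (10 mol%), 4 Å MS, toluene, 0 °C → rt; then p-TsOH·H2O (10 mol%), rt
Reagents that add atoms: none
Why: The chiral phosphoric acid hydrogen-bonds to a boronate oxygen of 7, raising the Lewis acidity of boron, and through its phosphoryl oxygen to the formyl C–H of 15; the γ-carbon of 7 then adds to the aldehyde carbon through a closed six-membered chair (Zimmerman–Traxler) transition state, the double bond moving to the exocyclic position to give borate 16. The closest known reaction type is the chiral phosphoric acid-catalysed allylboration of aldehydes with pinacol allylboronates, including γ-substituted 2-(alkoxycarbonyl)allylboronates that lactonise to β-substituted α-methylene-γ-butyrolactones. Ring A closes by 5-exo-trig acyl substitution of the C2 oxygen on the methyl ester (O1–C5 bond) with loss of methanol; the tert-butyl ester cannot compete because it is hindered and would give a four-membered ring. C2 is set by the catalyst: with the aldehyde chain equatorial, (R)-TRIP is expected to direct attack to the Re face, which gives (2S). C3 is relayed in the same transition state: the tert-butoxycarbonyl group is cis to CH2B in 7 and is forced axial, which gives the syn adduct and therefore the 2,3-cis lactone, (3S). The step needs γ-regioselectivity, which the cyclic allyl transfer provides, diastereoselectivity, which rests on the geometric purity and configurational stability of 7, and enantioselectivity, which is helped by the slow uncatalysed background reaction of this acceptor-substituted boronate. No base is present, so C3–H and the exocyclic alkene stay where they are formed, and the remote C14' centre is a spectator.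

Step 9
Reactants: 17 tert-butyl (2S,3S)-2-[(14S)-14-{[tert-butyl(dimethyl)silyl]oxy}pentadecyl]-4-methylidene-5-oxooxolane-3-carboxylate
Product: 18 (2S,3S)-2-[(14S)-14-hydroxypentadecyl]-4-methylidene-5-oxooxolane-3-carboxylic acid
Conditions: TFA–H2O (9:1), 0 °C → rt
Reagents that add atoms: none
Why: Acidolysis: the tert-butyl ester loses 2-methylpropene by alkyl–oxygen cleavage and the silyl ether is hydrolysed in the same medium. No base is used, so C3 and the exocyclic alkene are not at risk and no stereocentre is touched.

## Compound list

1 | trimethyl phosphonoacetate | COC(=O)CP(=O)(OC)OC | starting material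
2 | tert-butyl bromoacetate | CC(C)(C)OC(=O)CBr | starting material
3 | 4-tert-butyl 1-methyl 2-(dimethoxyphosphoryl)butanedioate (racemic) | COC(=O)C(CC(=O)OC(C)(C)C)P(=O)(OC)OC | intermediate
4 | 4-tert-butyl 1-methyl 2-methylidenebutanedioate | C=C(CC(=O)OC(C)(C)C)C(=O)OC | intermediate
5 | 4-tert-butyl 1-methyl 2-bromo-2-(bromomethyl)butanedioate (racemic) | COC(=O)C(Br)(CBr)CC(=O)OC(C)(C)C | intermediate
6 | 4-tert-butyl 1-methyl (2Z)-2-(bromomethyl)but-2-enedioate | COC(=O)/C(CBr)=C/C(=O)OC(C)(C)C | intermediate
7 | 4-tert-butyl 1-methyl (2E)-2-[(4,4,5,5-tetramethyl-1,3,2-dioxaborolan-2-yl)methyl]but-2-enedioate | COC(=O)/C(CB1OC(C)(C)C(C)(C)O1)=C/C(=O)OC(C)(C)C | intermediate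
8 | tridec-1-yne | C#CCCCCCCCCCCC | starting material
9 | (S)-2-methyloxirane | C[C@H]1CO1 | starting material
10 | lithium tridec-1-yn-1-ide | [Li+].[C-]#CCCCCCCCCCCC | intermediate
11 | (2S)-hexadec-4-yn-2-ol | C[C@H](O)CC#CCCCCCCCCCCC | intermediate
12 | (2S)-hexadec-15-yn-2-ol | C[C@H](O)CCCCCCCCCCCCC#C | intermediate
13 | tert-butyl{[(2S)-hexadec-15-yn-2-yl]oxy}dimethylsilane | C[C@H](O[Si](C)(C)C(C)(C)C)CCCCCCCCCCCCC#C | intermediate
14 | dicyclohexyl[(1E,15S)-15-{[tert-butyl(dimethyl)silyl]oxy}hexadec-1-en-1-yl]borane | C[C@H](O[Si](C)(C)C(C)(C)C)CCCCCCCCCCCC/C=C/B(C1CCCCC1)C1CCCCC1 | intermediate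
15 | (15S)-15-{[tert-butyl(dimethyl)silyl]oxy}hexadecanal | C[C@H](O[Si](C)(C)C(C)(C)C)CCCCCCCCCCCCCC=O | intermediate
16 | 4-tert-butyl 1-methyl (3S)-3-[(1S,15S)-15-{[tert-butyl(dimethyl)silyl]oxy}-1-[(4,4,5,5-tetramethyl-1,3,2-dioxaborolan-2-yl)oxy]hexadecyl]-2-methylidenebutanedioate | COC(=O)C(=C)[C@H](C(=O)OC(C)(C)C)[C@@H](OB1OC(C)(C)C(C)(C)O1)CCCCCCCCCCCCC[C@H](C)O[Si](C)(C)C(C)(C)C | intermediate
17 | tert-butyl (2S,3S)-2-[(14S)-14-{[tert-butyl(dimethyl)silyl]oxy}pentadecyl]-4-methylidene-5-oxooxolane-3-carboxylate | C=C1C(=O)O[C@@H](CCCCCCCCCCCCC[C@H](C)O[Si](C)(C)C(C)(C)C)[C@H]1C(=O)OC(C)(C)C | intermediate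
18 | (2S,3S)-2-[(14S)-14-hydroxypentadecyl]-4-methylidene-5-oxooxolane-3-carboxylic acid | C=C1C(=O)O[C@@H](CCCCCCCCCCCCC[C@H](C)O)[C@H]1C(=O)O | target

## Step count and least certain steps

Total step count: 9. Longest linear sequence: 6 steps (steps 4, 5, 6, 7, 8, 9, from 8 and 9); the boronate arm (steps 1–3) joins at step 8.

**Step 8 (key step).** Most likely to go wrong: slow C–C bond formation, because both alkene carbons of 7 carry acceptor groups. This would leave time for acid-promoted 1,3-migration of boron, which would move bond formation to the CH2 terminus, and for poorly organised addition with weak facial discrimination of an unbranched aldehyde. The fallback replaces catalyst control by reagent control; it sets out from bromide 6 and aldehyde 15 and returns to the route at 17. Borylation of 6 with bis(diethyl D-tartrate glycolato)diboron under Pd2(dba)3 catalysis would give diethyl (4S,5S)-2-[(2E)-4-tert-butoxy-2-(methoxycarbonyl)-4-oxobut-2-en-1-yl]-1,3,2-dioxaborolane-4,5-dicarboxylate F1, whose boron is more Lewis acidic than that of 7. Used without purification, F1 would be combined with 15 (toluene, 4 Å MS, −78 °C → rt, no catalyst), so that the chiral boronate itself selects the aldehyde face; on the usual dipole-repulsion model the (S,S)-tartrate is the one expected to attack the Re face. The same chair transition state would give the cis adduct, which p-TsOH·H2O would close to 17.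

**Step 3.** Most likely to go wrong: loss of regio- and geometric integrity during C–B bond formation, through syn/anti isomerisation of the π-allyl intermediate or boron delivery to the ester-bearing terminus. The fallback changes the mechanism of C–B formation; it sets out from 6 and returns at 7. Amine-mediated SN2' substitution of 6 (DABCO, then KOAc, MeCN) would transpose the leaving group to give 4-tert-butyl 1-methyl 3-(acetyloxy)-2-methylidenebutanedioate F2. Copper-catalysed conjugate borylation and β-elimination of acetate (B2pin2, CuCl, KOAc, DMF, rt) would then place boron on the CH2 carbon with no π-allyl intermediate, and the elimination is expected to give the ester-trans alkene of 7.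

**Step 5.** Most likely to go wrong: stalled isomerisation that leaves mixtures of internal alkynes, and handling of the strongly basic amide. The fallback builds the chain by olefin metathesis; it sets out from 9 and returns at 15.
- Opening of 9 with but-3-enylmagnesium bromide (CuI cat., THF, −30 °C) would give (2S)-hept-6-en-2-ol F3.
- Silylation (TBSCl, imidazole) would give tert-butyl{[(2S)-hept-6-en-2-yl]oxy}dimethylsilane F4.
- Cross-metathesis with excess undec-10-enal (second-generation Grubbs catalyst, CH2Cl2, 40 °C) would give (10E,15S)-15-{[tert-butyl(dimethyl)silyl]oxy}hexadec-10-enal F5.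
- Hydrogenation (H2, Pd/C, EtOAc) would give 15.

**Step 2.** Most likely to go wrong: cleavage of the tert-butyl ester by adventitious HBr during bromine addition, and N-alkylation of the amine base by the reactive allylic bromide. The fallback uses radical substitution in place of addition–elimination; it sets out from 4 and returns at 6. Base-catalysed equilibration of 4 (Et3N cat., 40 °C) would move the double bond into conjugation to give 4-tert-butyl 1-methyl (2E)-2-methylbut-2-enedioate F6. Wohl–Ziegler bromination of the allylic methyl group (NBS, AIBN, PhCF3, 80 °C) would give 6 under neutral conditions.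

## Further compounds

F1 | step 8 | diethyl (4S,5S)-2-[(2E)-4-tert-butoxy-2-(methoxycarbonyl)-4-oxobut-2-en-1-yl]-1,3,2-dioxaborolane-4,5-dicarboxylate | COC(=O)/C(CB1O[C@H](C(=O)OCC)[C@@H](C(=O)OCC)O1)=C/C(=O)OC(C)(C)C
F2 | step 3 | 4-tert-butyl 1-methyl 3-(acetyloxy)-2-methylidenebutanedioate (racemic) | C=C(C(=O)OC)C(OC(C)=O)C(=O)OC(C)(C)C
F3 | step 5 | (2S)-hept-6-en-2-ol | C[C@H](O)CCCC=C
F4 | step 5 | tert-butyl{[(2S)-hept-6-en-2-yl]oxy}dimethylsilane | C[C@H](O[Si](C)(C)C(C)(C)C)CCCC=C
F5 | step 5 | (10E,15S)-15-{[tert-butyl(dimethyl)silyl]oxy}hexadec-10-enal | C[C@H](O[Si](C)(C)C(C)(C)C)CCC/C=C/CCCCCCCCC=O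
F6 | step 2 | 4-tert-butyl 1-methyl (2E)-2-methylbut-2-enedioate | COC(=O)/C(C)=C/C(=O)OC(C)(C)C
A1 | alternative 1 | (2S,3S)-2-[(14S)-14-{[tert-butyl(dimethyl)silyl]oxy}pentadecyl]-5-oxooxolane-3-carboxylic acid | C1C(=O)O[C@@H](CCCCCCCCCCCCC[C@H](C)O[Si](C)(C)C(C)(C)C)[C@H]1C(=O)O
A2 | alternative 2 | tert-butyl{[(2S,16Z)-18-(benzyloxy)octadec-16-en-2-yl]oxy}dimethylsilane | C[C@H](O[Si](C)(C)C(C)(C)C)CCCCCCCCCCCCC/C=C\COCc1ccccc1
A3 | alternative 2 | (3S,4S)-3-[(benzyloxy)methyl]-2,2-dichloro-4-[(14S)-14-{[tert-butyl(dimethyl)silyl]oxy}pentadecyl]cyclobutan-1-one | ClC1(Cl)C(=O)[C@@H](CCCCCCCCCCCCC[C@H](C)O[Si](C)(C)C(C)(C)C)[C@H]1COCc1ccccc1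
A4 | alternative 3 | tert-butyl (2S,3S,17S)-17-{[tert-butyl(dimethyl)silyl]oxy}-2-ethynyl-3-hydroxyoctadecanoate | C#C[C@H](C(=O)OC(C)(C)C)[C@@H](O)CCCCCCCCCCCCC[C@H](C)O[Si](C)(C)C(C)(C)C
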